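**Retrosynthetic overview**
1. The plan rests on ring C. C3 and C4 are neighbouring oxygen-bearing carbons, and both hang from the ether oxygen O1 (C4 through C4a–C8a of ring A, C3 through C2). Each can therefore be read as a formyl carbon, and C3–C4 as an acyloin bond that only umpolung can make.
2. Target ⇒ (5-O-demethylation, 3-O-methylation, dehydrogenation) trans-3-hydroxychroman-4-one ⇒ carbene-catalysed benzoin closure of an aryl ether dialdehyde.
3. Dialdehyde ⇒ diol ⇒ formyl ester ⇒ O1–C2 bond, made by displacing an α-bromo arylacetate with 2-hydroxy-3,4,6-trimethoxybenzaldehyde.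
4. Rings A and B are bought as 1,2,3,5-tetramethoxybenzene and methyl 2-(2,4-dimethoxyphenyl)acetate. Ring C is the only ring formed, in step 7.

Key step: step 7

Assumption: the target is achiral, so all chiral intermediates are carried as racemates with one enantiomer drawn in each SMILES, and both starting materials are taken as purchasable.

Step 1
Reactants: 1 1,2,3,5-tetramethoxybenzene
Product: 3 2,3,4,6-tetramethoxybenzaldehyde, via aryl iminium chloride 2 (not isolated)
Conditions: POCl3, DMF, 0 → 60 °C; then ice–water
Reagents that add atoms: N,N-dimethylformamide CN(C)C=O; water O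
Why: Vilsmeier–Haack formylation, in which the two free ring positions of 1 are equivalent and strongly activated, so the chloroiminium ion attacks once, and the iminium group of 2 deactivates the ring against a second attack until water hydrolyses it.

Step 2
Reactants: 3 2,3,4,6-tetramethoxybenzaldehyde
Product: 4 2-hydroxy-3,4,6-trimethoxybenzaldehyde
Conditions: BCl3 (1.1 equiv), CH2Cl2, −78 → 0 °C; then H2O
Reagents that add atoms: none
Why: Chelation-directed Lewis acid ether cleavage, in which BCl3 bridges the formyl oxygen and an ortho methoxy oxygen, and of the two ortho groups the one at C2, twisted out of the ring plane between CHO and the C3 methoxy group, is the more basic and more strained and should fall first, the same preference seen when 2,3,4,6-tetramethoxyphenyl ketones give 2-hydroxy-3,4,6-trimethoxyphenyl ketones with Lewis acids.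

Step 3
Reactants: 5 methyl 2-(2,4-dimethoxyphenyl)acetate
Product: 7 racemic methyl 2-bromo-2-(2,4-dimethoxyphenyl)acetate, via silyl ketene acetal 6 (not isolated)
Conditions: LiN(SiMe3)2, Me3SiCl, THF, −78 °C; then NBS (1.0 equiv), −78 → −20 °C; used crude
Reagents that add atoms: N-bromosuccinimide O=C1CCC(=O)N1Br; chlorotrimethylsilane C[Si](C)(C)Cl (its atoms stay only in 6)
Why: Electrophilic α-bromination of an ester through its silyl ketene acetal, chosen because radical bromination would put bromine on the electron-rich dimethoxyphenyl ring, whereas 6 consumes NBS at −78 °C far faster than the arene does; the new stereocentre forms without control, so 7 is racemic.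

Step 4
Reactants: 4 2-hydroxy-3,4,6-trimethoxybenzaldehyde; 7 racemic methyl 2-bromo-2-(2,4-dimethoxyphenyl)acetate
Product: 8 racemic methyl 2-(2,4-dimethoxyphenyl)-2-(2-formyl-3,5,6-trimethoxyphenoxy)acetate
Conditions: K2CO3, DMF, rt
Reagents that add atoms: none
Why: Williamson ether synthesis, in which the potassium phenoxide of 4 displaces the doubly activated (benzylic and α-carbonyl) bromide by SN2 with inversion to form O1–C2 at room temperature, too mild for aldol closure of the product onto its own formyl group, and racemic 7 gives racemic 8.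

Step 5
Reactants: 8 racemic methyl 2-(2,4-dimethoxyphenyl)-2-(2-formyl-3,5,6-trimethoxyphenoxy)acetate
Product: 9 racemic 2-(2,4-dimethoxyphenyl)-2-[2-(hydroxymethyl)-3,5,6-trimethoxyphenoxy]ethanol
Conditions: LiAlH4, THF, 0 °C; then H2O, aq. NaOH
Reagents that add atoms: none
Why: Hydride reduction, in which LiAlH4 takes ester and aldehyde together to primary alcohols so the two carbonyl groups need not be told apart, while aryl and benzylic ethers and the C2 centre are left untouched.

Step 6
Reactants: 9 racemic 2-(2,4-dimethoxyphenyl)-2-[2-(hydroxymethyl)-3,5,6-trimethoxyphenoxy]ethanol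
Product: 10 racemic 2-[1-(2,4-dimethoxyphenyl)-2-oxoethoxy]-3,4,6-trimethoxybenzaldehyde
Conditions: Dess–Martin periodinane (2.5 equiv), pyridine, CH2Cl2, 0 °C → rt; used at once after a short silica plug
Reagents that add atoms: none
Why: Dess–Martin oxidation, which turns both primary alcohols into aldehydes under buffered, non-aqueous conditions that stop at the aldehyde level, spare the acid-sensitive electron-rich benzylic alcohol and limit enolisation of the α-aryl-α-aryloxy aldehyde.

Step 7
Reactants: 10 racemic 2-[1-(2,4-dimethoxyphenyl)-2-oxoethoxy]-3,4,6-trimethoxybenzaldehyde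
Product: 11 racemic trans-2-(2,4-dimethoxyphenyl)-3-hydroxy-5,7,8-trimethoxychroman-4-one
Conditions: 2-(pentafluorophenyl)-6,7-dihydro-5H-pyrrolo[2,1-c][1,2,4]triazol-2-ium tetrafluoroborate (15 mol %), i-Pr2NEt (30 mol %), CH2Cl2 (0.02 M), Ar, rt → 40 °C
Reagents that add atoms: none
Why: The triazolylidene freed by the amine adds to the aromatic formyl carbon (future C4), a proton shift gives the Breslow enaminol, this acyl anion equivalent attacks the aliphatic formyl carbon (future C3), and a second proton shift expels the carbene to leave the acyloin. The closest known reactions are the carbene-catalysed intramolecular crossed benzoin of 2-(2-oxoalkoxy)benzaldehydes to 3-hydroxychroman-4-ones and the acyloin cyclisation of aromatic–aliphatic dialdehydes. Ring C closes in the 6-exo-trig mode, the acceptor C=O lying outside the new ring. The one new stereocentre, C3, is set relative to C2 by a chair-like transition state with the C2 aryl group equatorial, and because H3 is α to the ketone the amine can equilibrate it through the enediol to the diequatorial 2,3-trans isomer; the achiral catalyst and racemic 10 give racemic 11. The step needs the aromatic aldehyde as donor, since an enaminol built on the aliphatic formyl group would carry the aryloxide on the neighbouring carbon and could expel it irreversibly; the substrate favours the right course because that formyl group sits on a tertiary carbon between an ortho-substituted aryl and an aryloxy group, which slows enaminol formation there, its α-oxygen makes it the better acceptor, and ortho-alkoxy groups favour carbene adducts of benzaldehydes. The weak base, the low electrophilicity of the tetraoxygenated benzaldehyde and high dilution hold back intermolecular coupling and the 5-exo aldol attack of a C2 enolate, which cannot dehydrate and so stays reversible.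

Step 8
Reactants: 11 racemic trans-2-(2,4-dimethoxyphenyl)-3-hydroxy-5,7,8-trimethoxychroman-4-one
Product: 12 2-(2,4-dimethoxyphenyl)-3-hydroxy-5,7,8-trimethoxy-4H-chromen-4-one
Conditions: I2 (20 mol %), DMSO, 110 °C
Reagents that add atoms: none
Why: Iodine-catalysed dehydrogenation with DMSO as terminal oxidant, the reaction type of the benzoin-to-benzil and flavanone-to-flavone conversions, in which iodination of the enediol at C3 and loss of HI raise the acyloin to the dicarbonyl level and enolisation towards C2 gives the aromatic 3-hydroxypyranone, erasing both stereocentres so that any cis isomer or transposed acyloin converges on 12.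

Step 9
Reactants: 12 2-(2,4-dimethoxyphenyl)-3-hydroxy-5,7,8-trimethoxy-4H-chromen-4-one
Product: 13 2-(2,4-dimethoxyphenyl)-3,5,7,8-tetramethoxy-4H-chromen-4-one
Conditions: MeI, K2CO3, acetone, reflux
Reagents that add atoms: iodomethane CI
Why: Williamson O-methylation, which needs no selectivity because the 3-hydroxyl is the only acidic group in 12.

Step 10
Reactants: 13 2-(2,4-dimethoxyphenyl)-3,5,7,8-tetramethoxy-4H-chromen-4-one
Product: 14 5-hydroxy-3,7,8,2',4'-pentamethoxyflavone
Conditions: BCl3 (1.2 equiv), CH2Cl2, −78 → 0 °C; then H2O
Reagents that add atoms: none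
Why: Chelation-directed ether cleavage, the established selective 5-O-demethylation of polymethoxyflavones, in which BCl3 bridges the C4 carbonyl oxygen and the peri 5-methoxy oxygen in a six-membered chelate and chloride removes that methyl, while the 3-methoxy group could only form a strained five-membered chelate and the 7-, 8-, 2'- and 4'-methoxy groups have no carbonyl partner.

**Compound list**
1 | 1,2,3,5-tetramethoxybenzene | COc1cc(OC)c(OC)c(OC)c1 | starting material
2 | dimethyl(2,3,4,6-tetramethoxybenzylidene)iminium chloride (not isolated) | COc1cc(OC)c(C=[N+](C)C)c(OC)c1OC.[Cl-] | intermediate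
3 | 2,3,4,6-tetramethoxybenzaldehyde | COc1cc(OC)c(C=O)c(OC)c1OC | intermediate
4 | 2-hydroxy-3,4,6-trimethoxybenzaldehyde | COc1cc(OC)c(C=O)c(O)c1OC | intermediate
5 | methyl 2-(2,4-dimethoxyphenyl)acetate | COC(=O)Cc1ccc(OC)cc1OC | starting material
6 | 2-(2,4-dimethoxyphenyl)-1-methoxy-1-(trimethylsilyloxy)ethene, E/Z mixture of no consequence (not isolated) | COC(O[Si](C)(C)C)=Cc1ccc(OC)cc1OC | intermediate
7 | racemic methyl 2-bromo-2-(2,4-dimethoxyphenyl)acetate, (S) drawn | COc1ccc([C@@H](C(=O)OC)Br)c(OC)c1 | intermediate
8 | racemic methyl 2-(2,4-dimethoxyphenyl)-2-(2-formyl-3,5,6-trimethoxyphenoxy)acetate, (R) drawn | COc1ccc([C@H](C(=O)OC)Oc2c(OC)c(OC)cc(OC)c2C=O)c(OC)c1 | intermediate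
9 | racemic 2-(2,4-dimethoxyphenyl)-2-[2-(hydroxymethyl)-3,5,6-trimethoxyphenoxy]ethanol, (R) drawn | COc1ccc([C@H](CO)Oc2c(OC)c(OC)cc(OC)c2CO)c(OC)c1 | intermediate
10 | racemic 2-[1-(2,4-dimethoxyphenyl)-2-oxoethoxy]-3,4,6-trimethoxybenzaldehyde, (R) drawn | COc1ccc([C@H](C=O)Oc2c(OC)c(OC)cc(OC)c2C=O)c(OC)c1 | intermediate
11 | racemic trans-2-(2,4-dimethoxyphenyl)-3-hydroxy-5,7,8-trimethoxychroman-4-one, (2R,3R) drawn | COc1ccc([C@@H]2[C@H](C(=O)c3c(OC)cc(OC)c(OC)c3O2)O)c(OC)c1 | intermediate
12 | 2-(2,4-dimethoxyphenyl)-3-hydroxy-5,7,8-trimethoxy-4H-chromen-4-one (3-hydroxy-5,7,8,2',4'-pentamethoxyflavone) | COc1ccc(-c2oc3c(OC)c(OC)cc(OC)c3c(=O)c2O)c(OC)c1 | intermediate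
13 | 2-(2,4-dimethoxyphenyl)-3,5,7,8-tetramethoxy-4H-chromen-4-one (3,5,7,8,2',4'-hexamethoxyflavone) | COc1ccc(-c2oc3c(OC)c(OC)cc(OC)c3c(=O)c2OC)c(OC)c1 | intermediate
14 | 5-hydroxy-3,7,8,2',4'-pentamethoxyflavone | COc1ccc(-c2oc3c(OC)c(OC)cc(O)c3c(=O)c2OC)c(OC)c1 | target

**Step count**
Total steps: 10. Longest linear sequence: 9 steps (1 → 3 → 4 → 8 → 9 → 10 → 11 → 12 → 13 → 14).

**Steps most likely to fail**

1. Step 7.
   - What may go wrong: the carbene may engage the aliphatic formyl group rather than the hindered, electron-rich aromatic one. Expulsion of the aryloxide from that enaminol (internal redox) would then cut O1–C2 irreversibly. Amine-induced enolisation at C2 may also drain material into aldol closure, or turnover may simply be too slow.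
   - Fallback: this closes ring C at O1–C2 instead of C3–C4 and sets out from 1.
     - Friedel–Crafts acetylation with AcCl and AlCl3 in Et2O, which also removes the flanked ortho methyl group, should give 1-(2-hydroxy-3,4,6-trimethoxyphenyl)ethanone F1.
     - Claisen–Schmidt condensation with 2,4-dimethoxybenzaldehyde (KOH, EtOH) leads to (E)-3-(2,4-dimethoxyphenyl)-1-(2-hydroxy-3,4,6-trimethoxyphenyl)prop-2-en-1-one F2.
     - Oxidative cyclisation with catalytic I2 in DMSO at 130 °C gives 2-(2,4-dimethoxyphenyl)-5,7,8-trimethoxy-4H-chromen-4-one F3.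
     - Epoxidation of the C2–C3 double bond of F3 with dimethyldioxirane, followed by acid-induced opening (catalytic p-TsOH), installs the 3-hydroxyl and comes back to the route at 12.

2. Step 3.
   - What may go wrong: bromination of the electron-rich ring, coupling of unreacted enolate with the bromide already formed, and solvolysis of the labile benzylic bromide during isolation.
   - Fallback: this avoids any halide and sets out from 5.
     - The potassium enolate (KN(SiMe3)2, THF, −78 °C) is hydroxylated with 3-phenyl-2-(phenylsulfonyl)oxaziridine to racemic methyl 2-(2,4-dimethoxyphenyl)-2-hydroxyacetate F4.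
     - A Mitsunobu reaction of F4 with phenol 4 (PPh3, diisopropyl azodicarboxylate, THF, 0 °C → rt) forms O1–C2 and comes back at 8.

3. Step 6.
   - What may go wrong: enolisation, hydration or air oxidation of the α-aryl-α-aryloxy aldehyde during oxidation and work-up, or lactol formation after the first oxidation followed by over-oxidation.
   - Fallback: this reaches the dialdehyde by reduction instead of oxidation and sets out from 8.
     - The formyl group is masked with HC(OMe)3 and catalytic p-TsOH in MeOH as racemic methyl 2-(2,4-dimethoxyphenyl)-2-[2-(dimethoxymethyl)-3,5,6-trimethoxyphenoxy]acetate F5.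
     - The ester is taken directly to the aldehyde level with i-Bu2AlH in toluene at −78 °C, where the α-oxygen stabilises the tetrahedral aluminium adduct. This gives racemic 2-(2,4-dimethoxyphenyl)-2-[2-(dimethoxymethyl)-3,5,6-trimethoxyphenoxy]acetaldehyde F6.
     - The very labile electron-rich aryl acetal is opened with pyridinium p-toluenesulfonate in wet acetone just before use, which returns to 10.

**Further compounds**
F1 | step 7 | 1-(2-hydroxy-3,4,6-trimethoxyphenyl)ethanone | CC(=O)c1c(O)c(OC)c(OC)cc1OC
F2 | step 7 | (E)-3-(2,4-dimethoxyphenyl)-1-(2-hydroxy-3,4,6-trimethoxyphenyl)prop-2-en-1-one | COc1ccc(/C=C/C(=O)c2c(O)c(OC)c(OC)cc2OC)c(OC)c1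
F3 | step 7 | 2-(2,4-dimethoxyphenyl)-5,7,8-trimethoxy-4H-chromen-4-one | COc1ccc(-c2cc(=O)c3c(OC)cc(OC)c(OC)c3o2)c(OC)c1
F4 | step 3 | racemic methyl 2-(2,4-dimethoxyphenyl)-2-hydroxyacetate, (S) drawn | COc1ccc([C@@H](C(=O)OC)O)c(OC)c1
F5 | step 6 | racemic methyl 2-(2,4-dimethoxyphenyl)-2-[2-(dimethoxymethyl)-3,5,6-trimethoxyphenoxy]acetate, (R) drawn | COc1ccc([C@H](C(=O)OC)Oc2c(OC)c(OC)cc(OC)c2C(OC)OC)c(OC)c1
F6 | step 6 | racemic 2-(2,4-dimethoxyphenyl)-2-[2-(dimethoxymethyl)-3,5,6-trimethoxyphenoxy]acetaldehyde, (R) drawn | COc1ccc([C@H](C=O)Oc2c(OC)c(OC)cc(OC)c2C(OC)OC)c(OC)c1
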